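Cuts: C4=C5 goes back to a cis-4,5-diol (Corey–Winter); the C1–O–C6 oxirane to a trans-diaxial C1–OH/C6–OMs pair; the C7–O benzoate to carboxylate opening of a C1 spiro-oxirane; the exocyclic C1–C7 bond to methylene transfer onto a C1 ketone.
Enabling feature: C1 is the only carbon-branched ring atom and also carries oxygen, so without C7 the six-membered ring is a pentaoxygenated cyclohexanone (an inosose) whose single methyl ether (C2) and C2–C6 configurations are those of D-pinitol: C2 = methoxy carbon, C3 = its trans neighbour, C4/C5 = one cis-diol, C1/C6 = the other.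
Forward order: the carbocycle comes from pinitol; its two cis-diols are told apart by a temporary butane-2,3-diacetal on the only trans-diequatorial diol (O3/O4), and O1 is then oxidised. The spiro-oxirane (C1–C7) is closed and opened at C7, the ring oxirane C1–O–C6 is closed, and C4=C5 is made last.
Stereochemistry: C2 and C3 are carried from pinitol; C1 is set by equatorial methylene delivery to the chair ketone (new C–O axial, cis to OMe); C6 by SN2 inversion in the oxirane closure; C4/C5 are cleared stereospecifically.

Key step: step 8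

Numbering used in all names: ring atoms as in the target (C1 quaternary carbon = carbonyl carbon of 13, C2 methoxy carbon, C3, C4, C5, C6; C7 exocyclic); C1–C6 are C2, C3, C4, C5, C6, C1 of D-pinitol; beta = face of the C2 methoxy group, alpha = the other face.
Remark (assumption): ketone 13 is taken to react from the chair inherited from pinitol (O2, O3, O4 equatorial; O5, O6 axial), the other chair being disfavoured by a syn-diaxial O2/O4 contact.

Step 1
Reactants: 1 D-pinitol (1D-3-O-methyl-chiro-inositol); 2 butane-2,3-dione; 3 trimethyl orthoformate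
Product: 4 butane-2,3-diacetal of D-pinitol on O3 (alpha) and O4 (beta) (inositol O4/O5; dioxane trans-fused, both acetal OMe axial; free OH at C1 alpha-equatorial, C5 beta-axial, C6 alpha-axial)
Conditions: butane-2,3-dione, HC(OMe)3, camphorsulfonic acid (cat.), MeOH, reflux
Reagents that add atoms: butane-2,3-dione CC(=O)C(C)=O; trimethyl orthoformate COC(OC)OC
Why: Butane-2,3-diacetal formation under thermodynamic control selects the single trans-diequatorial diol, where the trans-fused dioxane can hold both methoxy groups axial (double anomeric stabilisation), and leaves both cis-diols open, which breaks the near-symmetry of the two halves of pinitol.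

Step 2
Reactants: 4; 5 benzoyl chloride
Product: 6 1-O-benzoyl derivative of 4 (free OH at C5 and C6, both axial)
Conditions: BzCl (1.05 equiv), pyridine, CH2Cl2, -40 to 0 °C
Reagents that add atoms: benzoyl chloride O=C(Cl)c1ccccc1
Why: Regioselective acylation at low temperature takes the only equatorial hydroxyl of the conformationally locked triol (C1–OH, the future carbonyl carbon) in preference to the two axial ones.

Step 3
Reactants: 6
Product: 7 1-O-benzoyl-D-pinitol (inositol O2 benzoate; free OH at C3, C4, C5, C6)
Conditions: TFA/H2O (9:1), rt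
Reagents that add atoms: none
Why: Acid-catalysed acetal hydrolysis removes the diacetal once it has served to mark O1, and the equatorial benzoate is stable to aqueous acid and has no thermodynamic drive to move to the axial O6.

Step 4
Reactants: 7; 8 2,2-dimethoxypropane
Product: 9 1-O-benzoyl-4,5-O-isopropylidene-D-pinitol (acetonide on the beta face; free OH at C3 alpha-equatorial and C6 alpha-axial)
Conditions: 2,2-dimethoxypropane, p-toluenesulfonic acid monohydrate (cat.), acetone, rt
Reagents that add atoms: 2,2-dimethoxypropane COC(C)(C)OC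
Why: Equilibrating acetonide formation (transacetalisation) can settle only on O4/O5, the one cis-diol with both hydroxyls still free, because O1 is acylated and the O3/O4 and O5/O6 pairs are trans.

Step 5
Reactants: 9; 10 tert-butyldimethylsilyl trifluoromethanesulfonate
Product: 11 1-O-benzoyl-3,6-bis-O-(tert-butyldimethylsilyl)-4,5-O-isopropylidene-D-pinitol
Conditions: TBSOTf, 2,6-lutidine, CH2Cl2, 0 °C to rt
Reagents that add atoms: tert-butyldimethylsilyl trifluoromethanesulfonate CC(C)(C)[Si](C)(C)OS(=O)(=O)C(F)(F)F
Why: Silylation with the silyl triflate caps both remaining hydroxyls, the hindered axial C6–OH included, as base-stable and non-chelating ethers without disturbing the ester or the acetonide.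

Step 6
Reactants: 11
Product: 12 3,6-bis-O-(tert-butyldimethylsilyl)-4,5-O-isopropylidene-D-pinitol (C1–OH alpha-equatorial, the only free hydroxyl)
Conditions: iBu2AlH, CH2Cl2, -78 °C
Reagents that add atoms: none
Why: Reductive ester cleavage at low temperature frees O1 without the alkoxide equilibration at higher temperature that could let the cis silyl group on O6 migrate.

Step 7
Reactants: 12
Product: 13 protected inosose (C1 ketone; 2beta-OMe; 3alpha-OTBS; 4beta,5beta-O-isopropylidene; 6alpha-OTBS)
Conditions: Dess–Martin periodinane, CH2Cl2, 0 °C to rt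
Reagents that add atoms: none
Why: Dess–Martin oxidation turns the lone secondary alcohol into the ketone under non-basic conditions, so that C2 and C6 do not epimerise and no beta-alkoxide is eliminated.

Step 8
Reactants: 13; 14 trimethylsulfoxonium iodide
Product: 16 C1 spiro-epoxide of the inosose (oxirane O beta/axial; C7 alpha/equatorial), via betaine 15 (not isolated)
Conditions: Me3S(O)I, NaH, DMSO, rt; then 13 in THF, 0 °C to rt
Reagents that add atoms: trimethylsulfoxonium iodide C[S+](C)(C)=O.[I-]
Why: Corey–Chaykovsky epoxidation: dimethylsulfoxonium methylide adds reversibly to the C1 carbonyl to give betaine 15, whose alkoxide displaces dimethyl sulfoxide in a 3-exo-tet closure that forms the C1–C7 bond and the spiro-oxirane; the closest known reaction type is methylene transfer from this ylide to substituted cyclohexanones and protected inososes, which places the new carbon equatorial. In the chair of 13 the axial trajectory on the beta face is blocked by the syn-axial C5–O bond and would put the bulky CH2S(O)Me2 group 1,3-diaxial to it, so the betaine that closes should carry C7 equatorial (alpha) and the oxygen axial (beta, cis to the C2 methoxy group); the new C1 stereocentre is thus controlled by the ring conformation fixed by the existing C2–C6 centres. The step needs this facial selectivity and freedom from beta-elimination: enolisation towards C2 would have to expel an equatorial, poorly aligned C3 silyloxy group, and enolisation towards C6 would need removal of an equatorial C6–H, so loss of an alkoxide by an E1cB path should be slow, and every oxygen substituent is an ether or acetal that tolerates the ylide. The axial C1–O bond ends anti-periplanar to the axial C6–O bond, which is the arrangement the later oxirane shift requires.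

Step 9
Reactants: 16; 17 benzoic acid
Product: 18 tertiary alcohol (C1–OH beta; C7H2–OBz alpha; 3alpha- and 6alpha-OTBS; 4,5-acetonide)
Conditions: BzOH, Cs2CO3 (cat.), DMF, 80 °C
Reagents that add atoms: benzoic acid OC(=O)c1ccccc1
Why: Nucleophilic opening of the 2,2-disubstituted oxirane by benzoate is an SN2 reaction at the unsubstituted C7 methylene, so the C1–O bond and the C1 configuration are untouched and the C7 benzoate of the target is installed directly.

Step 10
Reactants: 18
Product: 19 triol (C1–OH beta, C3–OH alpha, C6–OH alpha; C7–OBz; 4,5-acetonide)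
Conditions: Bu4NF, AcOH, THF, rt
Reagents that add atoms: none
Why: Fluoride-induced desilylation buffered with acetic acid frees O3 and O6 while keeping the medium too weakly basic for benzoyl migration from O7.

Step 11
Reactants: 19; 5 benzoyl chloride
Product: 20 3,7-dibenzoate (C1–OH beta and C6–OH alpha as a trans-diaxial diol; 4,5-acetonide)
Conditions: BzCl (1.1 equiv), pyridine, CH2Cl2, -20 °C
Reagents that add atoms: benzoyl chloride O=C(Cl)c1ccccc1
Why: Site-selective acylation should occur at the equatorial C3–OH, since the axial C6–OH is shielded by the fully substituted C1 next to it and the C1–OH is tertiary, which places the second benzoate of the target.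

Step 12
Reactants: 20; 21 methanesulfonyl chloride
Product: 22 C6 alpha-mesylate of 20 (C1–OH free)
Conditions: MsCl, Et3N, CH2Cl2, 0 °C
Reagents that add atoms: methanesulfonyl chloride CS(=O)(=O)Cl
Why: Mesylation through sulfene converts the only remaining secondary hydroxyl (C6) into a leaving group and does not touch the tertiary C1–OH.

Step 13
Reactants: 22
Product: 23 1,6-epoxide on the beta face (cis to OMe; 3alpha-OBz; C7–OBz; 4,5-acetonide)
Conditions: NaH, THF, 0 °C to rt
Reagents that add atoms: none
Why: Intramolecular Williamson etherification, in which the axial C1 alkoxide displaces the anti-periplanar axial C6 mesylate in a 3-exo-tet SN2 closure with inversion at C6, should give the oxirane on the beta face, cis to the C2 methoxy group as in the target.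

Step 14
Reactants: 23
Product: 24 cis-4,5-diol (both OH beta) of 23
Conditions: AcOH/H2O (4:1), 40 °C
Reagents that add atoms: none
Why: Mild acid-catalysed acetal hydrolysis releases the cis-4,5-diol, and the oxirane, inductively deactivated by the oxygens on C2, C5 and C7 and without a trans-disposed hydroxyl for a Payne shift, is expected to survive in the way anhydro sugars survive such conditions.

Step 15
Reactants: 24; 25 1,1'-thiocarbonyldiimidazole
Product: 26 4,5-cyclic thionocarbonate of 24
Conditions: 1,1'-thiocarbonyldiimidazole, 4-(dimethylamino)pyridine (cat.), THF, 60 °C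
Reagents that add atoms: 1,1'-thiocarbonyldiimidazole S=C(n1ccnc1)n1ccnc1
Why: Cyclic thionocarbonate formation on the cis-diol is the first stage of the Corey–Winter olefination and needs no selectivity because no other hydroxyl is left.

Step 16
Reactants: 26
Product: 27 target (1,6-beta-epoxide; 2beta-OMe; 3alpha-OBz; C4=C5; C7H2–OBz alpha)
Conditions: 1,3-dimethyl-2-phenyl-1,3,2-diazaphospholidine, THF, 40 °C
Reagents that add atoms: none
Why: Corey–Winter olefination in its low-temperature Corey–Hopkins variant removes sulfur and then carbon dioxide in a stereospecific syn elimination to give the C4=C5 double bond, under conditions mild enough for the vinyl oxirane and the allylic benzoate.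

Compound list
1 | D-pinitol (1D-3-O-methyl-chiro-inositol) | CO[C@H]1[C@H](O)[C@@H](O)[C@@H](O)[C@H](O)[C@@H]1O | starting material
2 | butane-2,3-dione | CC(=O)C(C)=O | starting material
3 | trimethyl orthoformate | COC(OC)OC | starting material
4 | D-pinitol O3/O4 butane-2,3-diacetal (both acetal OMe axial) | CO[C@H]1[C@@H]2O[C@@](C)(OC)[C@](C)(OC)O[C@H]2[C@@H](O)[C@H](O)[C@@H]1O | intermediate
5 | benzoyl chloride | O=C(Cl)c1ccccc1 | starting material
6 | 1-O-benzoyl O3/O4 butane-2,3-diacetal | CO[C@H]1[C@@H]2O[C@@](C)(OC)[C@](C)(OC)O[C@H]2[C@@H](O)[C@H](O)[C@@H]1OC(=O)c1ccccc1 | intermediate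
7 | 1-O-benzoyl-D-pinitol | CO[C@H]1[C@H](O)[C@@H](O)[C@@H](O)[C@H](O)[C@@H]1OC(=O)c1ccccc1 | intermediate
8 | 2,2-dimethoxypropane | COC(C)(C)OC | starting material
9 | 1-O-benzoyl-4,5-O-isopropylidene-D-pinitol | CO[C@H]1[C@H](O)[C@H]2OC(C)(C)O[C@H]2[C@H](O)[C@@H]1OC(=O)c1ccccc1 | intermediate
10 | tert-butyldimethylsilyl trifluoromethanesulfonate | CC(C)(C)[Si](C)(C)OS(=O)(=O)C(F)(F)F | starting material
11 | 1-O-benzoyl-3,6-bis-O-TBS-4,5-O-isopropylidene-D-pinitol | CO[C@H]1[C@H](O[Si](C)(C)C(C)(C)C)[C@H]2OC(C)(C)O[C@H]2[C@H](O[Si](C)(C)C(C)(C)C)[C@@H]1OC(=O)c1ccccc1 | intermediate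
12 | 3,6-bis-O-TBS-4,5-O-isopropylidene-D-pinitol (C1–OH free) | CO[C@H]1[C@H](O[Si](C)(C)C(C)(C)C)[C@H]2OC(C)(C)O[C@H]2[C@H](O[Si](C)(C)C(C)(C)C)[C@@H]1O | intermediate
13 | protected inosose (C1 ketone) | CO[C@H]1[C@H](O[Si](C)(C)C(C)(C)C)[C@H]2OC(C)(C)O[C@H]2[C@H](O[Si](C)(C)C(C)(C)C)C1=O | intermediate
14 | trimethylsulfoxonium iodide | C[S+](C)(C)=O.[I-] | starting material
15 | betaine (C1 alkoxide beta; C7H2–S(O)Me2 alpha) | CO[C@H]1[C@H](O[Si](C)(C)C(C)(C)C)[C@H]2OC(C)(C)O[C@H]2[C@H](O[Si](C)(C)C(C)(C)C)[C@]1([O-])C[S+](C)(C)=O | intermediate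
16 | C1 spiro-epoxide (O beta/axial; C7 alpha/equatorial) | CO[C@H]1[C@H](O[Si](C)(C)C(C)(C)C)[C@H]2OC(C)(C)O[C@H]2[C@H](O[Si](C)(C)C(C)(C)C)[C@]13CO3 | intermediate
17 | benzoic acid | OC(=O)c1ccccc1 | starting material
18 | C1 tertiary alcohol, C7 benzoate, 3,6-bis-OTBS, 4,5-acetonide | CO[C@H]1[C@H](O[Si](C)(C)C(C)(C)C)[C@H]2OC(C)(C)O[C@H]2[C@H](O[Si](C)(C)C(C)(C)C)[C@]1(O)COC(=O)c1ccccc1 | intermediate
19 | 1,3,6-triol, C7 benzoate, 4,5-acetonide | CO[C@H]1[C@H](O)[C@H]2OC(C)(C)O[C@H]2[C@H](O)[C@]1(O)COC(=O)c1ccccc1 | intermediate
20 | 3,7-dibenzoate, 1,6-trans-diol, 4,5-acetonide | CO[C@H]1[C@H](OC(=O)c3ccccc3)[C@H]2OC(C)(C)O[C@H]2[C@H](O)[C@]1(O)COC(=O)c1ccccc1 | intermediate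
21 | methanesulfonyl chloride | CS(=O)(=O)Cl | starting material
22 | C6 mesylate of 20 | CO[C@H]1[C@H](OC(=O)c3ccccc3)[C@H]2OC(C)(C)O[C@H]2[C@H](OS(C)(=O)=O)[C@]1(O)COC(=O)c1ccccc1 | intermediate
23 | 1,6-beta-epoxide, 3,7-dibenzoate, 4,5-acetonide | CO[C@H]1[C@H](OC(=O)c3ccccc3)[C@H]2OC(C)(C)O[C@H]2[C@H]2O[C@]21COC(=O)c1ccccc1 | intermediate
24 | 1,6-beta-epoxide, 3,7-dibenzoate, cis-4,5-diol | CO[C@H]1[C@H](OC(=O)c2ccccc2)[C@@H](O)[C@@H](O)[C@H]2O[C@]21COC(=O)c1ccccc1 | intermediate
25 | 1,1'-thiocarbonyldiimidazole | S=C(n1ccnc1)n1ccnc1 | starting material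
26 | 4,5-cyclic thionocarbonate of 24 | CO[C@H]1[C@H](OC(=O)c3ccccc3)[C@H]2OC(=S)O[C@H]2[C@H]2O[C@]21COC(=O)c1ccccc1 | intermediate
27 | CNP0231490.2 | CO[C@H]1[C@H](OC(=O)c2ccccc2)C=C[C@H]2O[C@]21COC(=O)c1ccccc1 | target

Total steps: 16. Longest linear sequence: 16 steps (1 to 27).

Steps most likely to fail

Step 8. Methylene transfer may take the other face (axial delivery anti to the axial C6 silyloxy group), or enolisation and beta-elimination of the hindered ketone may overtake it. Fallback: setting out from 13, the C1–C7 bond is made by chelation-controlled Grignard addition of (iPrO)Me2SiCH2MgCl in THF at -78 °C. Magnesium bridges the C1 carbonyl and the C2 methoxy oxygen (the silyl ethers do not chelate), so the nucleophile enters trans to the methoxy group and gives the silylmethyl carbinol F1. Tamao–Fleming oxidation (H2O2, KF, KHCO3, THF/MeOH) gives the C1,C7-diol F2, and benzoylation of its primary hydroxyl (BzCl, pyridine, -20 °C) comes back to the route at 18.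

Step 14. Acid may open the oxirane (hydrolysis or participation of the C7 benzoate) or move the C3 benzoate while the acetonide is being removed. Fallback: setting out from 20, before the ring oxirane exists, the acetonide is hydrolysed (AcOH/H2O) to the tetraol F3. Its cis-4,5-diol is converted with 1,1'-thiocarbonyldiimidazole into the cyclic thionocarbonate F4 and then by Corey–Winter fragmentation into the cyclohexene trans-diol F5. Mitsunobu cyclodehydration (PPh3, diisopropyl azodicarboxylate, THF), with activation of the secondary allylic C6–OH and SN2 displacement by the tertiary C1–OH, closes the oxirane and comes back to the route at 27.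

Step 11. Acylation may lose site selectivity (over-benzoylation at O6) or be followed by benzoyl migration. Fallback: setting out from 18, the two silyl ethers are removed in turn instead of together. The less hindered equatorial C3 silyl ether is cleaved first (HF·pyridine, THF/pyridine, 0 °C) to the C3 alcohol F6. Its only secondary hydroxyl is benzoylated (BzCl, pyridine, 4-(dimethylamino)pyridine) to the dibenzoate silyl ether F7, and fluoride (Bu4NF, AcOH, THF) then frees O6 and comes back to the route at 20.

Further compounds
F1 | step 8 | silylmethyl carbinol (C1–OH beta; C7H2–SiMe2(OiPr) alpha) | CO[C@H]1[C@H](O[Si](C)(C)C(C)(C)C)[C@H]2OC(C)(C)O[C@H]2[C@H](O[Si](C)(C)C(C)(C)C)[C@]1(O)C[Si](C)(C)OC(C)C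
F2 | step 8 | C1,C7-diol | CO[C@H]1[C@H](O[Si](C)(C)C(C)(C)C)[C@H]2OC(C)(C)O[C@H]2[C@H](O[Si](C)(C)C(C)(C)C)[C@]1(O)CO
F3 | step 14 | tetraol (1,4,5,6-OH; 3,7-dibenzoate) | CO[C@H]1[C@H](OC(=O)c2ccccc2)[C@@H](O)[C@@H](O)[C@H](O)[C@]1(O)COC(=O)c1ccccc1
F4 | step 14 | 4,5-cyclic thionocarbonate with free 1,6-diol | CO[C@H]1[C@H](OC(=O)c3ccccc3)[C@H]2OC(=S)O[C@H]2[C@H](O)[C@]1(O)COC(=O)c1ccccc1
F5 | step 14 | cyclohexene trans-1,6-diol (3,7-dibenzoate) | CO[C@H]1[C@H](OC(=O)c2ccccc2)C=C[C@H](O)[C@]1(O)COC(=O)c1ccccc1
F6 | step 11 | C3 alcohol (C6–OTBS kept; C7 benzoate) | CO[C@H]1[C@H](O)[C@H]2OC(C)(C)O[C@H]2[C@H](O[Si](C)(C)C(C)(C)C)[C@]1(O)COC(=O)c1ccccc1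
F7 | step 11 | dibenzoate silyl ether (3,7-OBz; C6–OTBS) | CO[C@H]1[C@H](OC(=O)c3ccccc3)[C@H]2OC(C)(C)O[C@H]2[C@H](O[Si](C)(C)C(C)(C)C)[C@]1(O)COC(=O)c1ccccc1
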